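**Assumption:** the SMILES gives no descriptor for the C6–C8'' biaryl axis, so the racemic mixture of atropisomers is taken as the target.

## The problem

Compound 8 is a dimer of acacetin (5,7-dihydroxy-4'-methoxyflavone) in which C6 of ring A of unit 1 is bonded to C8'' of ring A of unit 2; it has no stereocentre, and its only stereo-element is the biaryl axis, flanked by O5, O7, O7'' and C8a''–O1''. The flavones themselves are easy, but the junction is not: the halves are identical yet joined through different positions, and in a 5,7-dioxygenated flavone C6 and C8 are both ortho to O7 and both lie between two oxygens. Neither a dimerization of the flavone nor the closure of two pyranones onto a symmetric hexaoxygenated biphenyl can therefore tell the two sites apart, and the bond joins two electron-rich carbons that each carry two ortho oxygens, the worst case for a cross-coupling. The feature that opens the problem lies in the two rings A: both carry oxygen on the same three alternating carbons (C5, C7, C8a), and the biaryl carbon is para to C8a–O1 in unit 1 (C6) but ortho to C8a''–O1'' in unit 2 (C8''). With the three-carbon bridges C2–C3–C4 removed, the two rings A are thus two copies of one 3,5-dioxygenated phenol, whose phenol oxygen is the later pyran oxygen, joined ortho to para. In the ring of unit 1 the two carbons next to C8a (C4a and C8) are then equivalent and in the ring of unit 2 one of them is the biaryl carbon, so a pyranone closed from O1 at the C4–C4a bond can only face the right way. The two ring-B methyl ethers must outlast the release of four phenols, so the ring-A oxygens cannot be methyl ethers, and the C2=C3 bonds are reducible. A free 5-OH beside C4=O allows Wessely–Moser equilibration of C6- and C8-linked flavones in hot acid, so both pyranones must be closed while O5 and O5'' are capped.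

## Retrosynthesis

**8 ⇒ 7.** The four O-benzyl bonds at O5, O7, O5'' and O7'' are cut first. Benzyl is chosen over methyl because hydrogenolysis leaves the two anisyl ethers alone, whereas any demethylation would have to choose between 7-OMe and 4'-OMe. The forward reaction must cleave four hindered ethers without reducing C2=C3.

**7 ⇒ 5 (through 6).** Both pyranones are cut at the acyl–arene bonds C4–C4a and C4''–C4a'', not at the usual O1–C2 bond.
- The usual cut needs the acyl groups already on the rings. That means either a regioselective C-acylation of 2 in competition with its most nucleophilic carbon (the later C6''), or a choice between two flanking oxygens.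
- With the acid tethered through O1, the acylium can only reach a carbon ortho to that oxygen: C4a or C8 (equivalent) in unit 1, and C4a'' alone in unit 2, since the other neighbour of C8a'' is the biaryl carbon.
- Diacid 5 has two rings fewer than 7 and a mirror plane, so no axis to control. Its alkene geometry does not matter because the acylium (a ketene–oxocarbenium cation) rotates freely.
- The forward reaction must be mild enough for benzyl ethers, hence the mixed anhydride 6.

**5 ⇒ 4 ⇒ 2 + 3.** The two vinyl ether bonds O1–C2 and O1''–C2'' are cut, after changing the acids to esters. Forward, both phenols of 2 add to alkynoate 3. All of C2, C3, C4 and ring B of each unit come from one commercial ester used twice, in two directions at once. The addition must go through oxygen, not carbon, and must also succeed at the phenol beside the biaryl bond.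

**2 ⇒ 1 + 1.** The biaryl bond is cut last, where both partners are the same commercial phenol 1.
- Atom mapping: C2 of one molecule of 1 becomes C8''; C4 of the other becomes C6; the phenol oxygens become O1'' and O1; the benzyloxy oxygens become O5, O7, O5'' and O7''.
- At this stage the C6/C8 question has become ortho versus para to a free phenol oxygen, which is the selectivity that phenol-coupling catalysts are made to control.
- In 2 each ring has exactly one free OH, the one that will become the pyran oxygen. The coupling therefore makes the hindered bond and differentiates the six oxygens in one operation.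
- The forward reaction must give ortho–para union and stop at the dimer.

## Roads not taken

**Alternative 1:** cut the C6–C8'' bond between two complete flavones, the route most would draw first. Acacetin A1 would be converted into the 6-iodide A2 and the 8-boronate A3, and these joined by Suzuki–Miyaura coupling to 7.
- Each half needs its own site-selective iodination. C6 is reached only with the 5-OH free (chelate-directed) and then needs the sluggish capping of that chelated phenol. C8 is reached only on the fully alkylated flavone and then needs borylation of a hindered iodide.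
- The coupling must join two carbons that each carry two ortho oxygens. Protodeboronation of the 2,6-dioxygenated boronate competes with slow transmetalation.
- It would take roughly twice as many operations as the chosen route, and it treats the identity of the two halves as a nuisance instead of using it.

**Alternative 2:** cut both O1–C2 bonds (closure at the heteroatom) back to a symmetric biphenyl. The diacetyl hexaol A4 would be condensed to the bis-chalcone A5 and both pyranones closed oxidatively (I2, DMSO).
- In A4 and A5 each acyl group lies between two free hydroxyls, one ortho and one para to the axis. The target needs the para oxygen in one ring and the ortho oxygen in the other.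
- Nothing in the symmetric substrate makes that choice. The 6,6''-dimer A6, the 8,8''-dimer A7 and 8 would form together, and hot acid would interconvert them by Wessely–Moser ring opening.
- Differentiating the four flanking hydroxyls with protecting groups brings the original problem back. In 2 that differentiation comes free with the coupling.

**Alternative 3:** make the C6–C8'' bond by direct oxidative dimerization of acacetin A1 (one-electron oxidant or anode), with no prefunctionalization.
- Ring A of A1 is deactivated by the C4 carbonyl and the chelated 5-OH.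
- The phenol that is oxidized (7-OH) has C6 and C8 both ortho to it, so A6, A7 and 8 are expected together, along with couplings through ring B and C3.
- The 7-phenoxyl radical carries spin on O7 as well as on C6 and C8, so carbon–oxygen union competes with carbon–carbon union. Diaryl ethers such as the 7-O–8'' ether A8 are therefore expected in the same mixture.
- The chosen plan keeps the oxidative union but moves it to phenol 1. There the ring is not yet deactivated, and the two sites are ortho and para to the oxygen that guides the catalyst.

Key step: step 1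

## Route

Step 1
Reactants: 1 3,5-bis(benzyloxy)phenol (two molecules)
Product: 2 2',4,6,6'-tetrakis(benzyloxy)-[1,1'-biphenyl]-2,4'-diol
Conditions: Cr(salen)Cl (10 mol %; trivalent chromium; salen = dianion of N,N'-bis(3,5-di-tert-butylsalicylidene)cyclohexane-1,2-diamine), O2 (1 atm), ClCH2CH2Cl, 60 °C, stopped at partial conversion, 1 recovered
Reagents that add atoms: none
Why: Aerobic chromium–salen-catalysed oxidative homo-coupling of a phenol with free ortho and para sites, a reaction type for which ortho–para dimers are known. The catalyst, oxidized by O2 to a high-valent oxo-chromium species, binds one molecule of 1 as phenoxide and oxidizes it by one electron; a second, free molecule of 1 attacks this electrophilic metal-bound partner through carbon, and loss of a second electron and two protons (tautomerization of both dienone rings) gives the biphenol while O2 returns the catalyst and forms water. The selectivity needed is ortho on one partner and para on the other, against ortho–ortho and para–para dimers, together with a stop at the dimer. The bound partner should react at C2 because its oxygen is held on the metal and the new bond forms next to it (C2 and C6 are equivalent); the free partner should react at C4, its most nucleophilic carbon, para to OH and ortho to both benzyloxy groups, the site where 3,5-dialkoxyphenols are formylated and azo-coupled. Para–para union would put four benzyloxy groups around the new bond and is the most hindered of the three modes; ortho–ortho union needs the free partner to use its less nucleophilic ortho carbon. Product 2 should be a poorer ligand than 1, since its ortho OH is shielded by the new aryl group, and partial conversion limits trimers and oxygenation at the free para position. No ring is closed and no stereocentre is formed: the ring that becomes ring A of unit 1 is symmetrically substituted, so 2 has a mirror plane and the axis becomes stereogenic only in step 4.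

Step 2
Reactants: 2 2',4,6,6'-tetrakis(benzyloxy)-[1,1'-biphenyl]-2,4'-diol; 3 methyl 3-(4-methoxyphenyl)prop-2-ynoate (2.4 equiv)
Product: 4 dimethyl (2Z,2'Z)-3,3'-{[2',4,6,6'-tetrakis(benzyloxy)-[1,1'-biphenyl]-2,4'-diyl]bis(oxy)}bis[3-(4-methoxyphenyl)prop-2-enoate]
Conditions: Cs2CO3 (0.3 equiv), DMF, 80 °C
Reagents that add atoms: none
Why: Two-fold oxa-Michael addition of the phenoxides to the aryl-bearing carbon of the alkynoate, the first half of the aryloxycinnamate route to flavones; caesium phenoxides in DMF should react at oxygen, and anti addition should give the Z enol ethers drawn. The geometry is not critical because step 4 equilibrates it, and no stereocentre is formed.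

Step 3
Reactants: 4 dimethyl (2Z,2'Z)-3,3'-{[2',4,6,6'-tetrakis(benzyloxy)-[1,1'-biphenyl]-2,4'-diyl]bis(oxy)}bis[3-(4-methoxyphenyl)prop-2-enoate]
Product: 5 (2Z,2'Z)-3,3'-{[2',4,6,6'-tetrakis(benzyloxy)-[1,1'-biphenyl]-2,4'-diyl]bis(oxy)}bis[3-(4-methoxyphenyl)prop-2-enoic acid]
Conditions: LiOH·H2O (6 equiv), THF–MeOH–H2O, 40 °C; then 1 M HCl to pH 3
Reagents that add atoms: lithium hydroxide, [Li+].[OH-]
Why: Saponification of two methyl esters; the enol ether carbons carry an aryl and an aryloxy group and are shielded, so attack at the ester carbonyl should outrun conjugate displacement of aryloxide. Benzyl ethers, aryl methyl ethers and the enol ethers are stable to base.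

Step 4
Reactants: 5 (2Z,2'Z)-3,3'-{[2',4,6,6'-tetrakis(benzyloxy)-[1,1'-biphenyl]-2,4'-diyl]bis(oxy)}bis[3-(4-methoxyphenyl)prop-2-enoic acid]
Product: 7 5,7-bis(benzyloxy)-6-[5,7-bis(benzyloxy)-2-(4-methoxyphenyl)-4-oxo-4H-chromen-8-yl]-2-(4-methoxyphenyl)-4H-chromen-4-one (racemic), via bis(trifluoroacetic) mixed anhydride 6 (not isolated)
Conditions: (CF3CO)2O (3 equiv), CH2Cl2 (0.01 M), 0 °C to rt
Reagents that add atoms: none
Why: Two-fold intramolecular Friedel–Crafts acylation (6-exo closure of each pyranone at C4–C4a) through the mixed anhydride, as used for xanthones and chromones on alkoxy-activated rings. Each acylium can reach only a carbon ortho to its own enol-ether oxygen, which is the single free neighbour of C8a'' in unit 2 and either of two equivalent carbons in unit 1, so only the 6,8''-linked bis-flavone can form, and the E/Z geometry is levelled because the acylium is a freely rotating ketene–oxocarbenium cation. The axis becomes stereogenic here by closure on one of two enantiotopic carbons, without control, giving the racemate.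

Step 5
Reactants: 7 5,7-bis(benzyloxy)-6-[5,7-bis(benzyloxy)-2-(4-methoxyphenyl)-4-oxo-4H-chromen-8-yl]-2-(4-methoxyphenyl)-4H-chromen-4-one
Product: 8 5,7-dihydroxy-6-[5,7-dihydroxy-2-(4-methoxyphenyl)-4-oxo-4H-chromen-8-yl]-2-(4-methoxyphenyl)-4H-chromen-4-one (racemic; CNP0226117.0)
Conditions: H2 (1 atm), Pd/C (10 wt %), THF–MeOH, rt
Reagents that add atoms: none
Why: Hydrogenolysis of four benzyl aryl ethers; aryl methyl ethers, the chromone carbonyls and the biaryl bond are not touched, and the conjugated C2=C3 bonds of flavones are reduced much more slowly than benzyl ethers are cleaved at 1 atm. No acid is present, so the freed 5-OH groups cannot start a Wessely–Moser isomerization.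

## Compound list

1 | 3,5-bis(benzyloxy)phenol | Oc1cc(OCc2ccccc2)cc(OCc2ccccc2)c1 | starting material
2 | 2',4,6,6'-tetrakis(benzyloxy)-[1,1'-biphenyl]-2,4'-diol | Oc1cc(OCc2ccccc2)cc(OCc2ccccc2)c1-c1c(OCc2ccccc2)cc(O)cc1OCc1ccccc1 | intermediate
3 | methyl 3-(4-methoxyphenyl)prop-2-ynoate | COC(=O)C#Cc1ccc(OC)cc1 | starting material
4 | dimethyl (2Z,2'Z)-3,3'-{[2',4,6,6'-tetrakis(benzyloxy)-[1,1'-biphenyl]-2,4'-diyl]bis(oxy)}bis[3-(4-methoxyphenyl)prop-2-enoate] | COC(=O)/C=C(\Oc1cc(OCc2ccccc2)cc(OCc2ccccc2)c1-c1c(OCc2ccccc2)cc(O/C(=C\C(=O)OC)c2ccc(OC)cc2)cc1OCc1ccccc1)c1ccc(OC)cc1 | intermediate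
5 | (2Z,2'Z)-3,3'-{[2',4,6,6'-tetrakis(benzyloxy)-[1,1'-biphenyl]-2,4'-diyl]bis(oxy)}bis[3-(4-methoxyphenyl)prop-2-enoic acid] | OC(=O)/C=C(\Oc1cc(OCc2ccccc2)cc(OCc2ccccc2)c1-c1c(OCc2ccccc2)cc(O/C(=C\C(=O)O)c2ccc(OC)cc2)cc1OCc1ccccc1)c1ccc(OC)cc1 | intermediate
6 | bis(trifluoroacetic) mixed anhydride of 5 | FC(F)(F)C(=O)OC(=O)/C=C(\Oc1cc(OCc2ccccc2)cc(OCc2ccccc2)c1-c1c(OCc2ccccc2)cc(O/C(=C\C(=O)OC(=O)C(F)(F)F)c2ccc(OC)cc2)cc1OCc1ccccc1)c1ccc(OC)cc1 | intermediate (not isolated)
7 | 5,7-bis(benzyloxy)-6-[5,7-bis(benzyloxy)-2-(4-methoxyphenyl)-4-oxo-4H-chromen-8-yl]-2-(4-methoxyphenyl)-4H-chromen-4-one (racemic) | COc1ccc(-c2cc(=O)c3c(OCc7ccccc7)c(-c4c(OCc7ccccc7)cc(OCc7ccccc7)c5c(=O)cc(-c6ccc(OC)cc6)oc45)c(OCc7ccccc7)cc3o2)cc1 | intermediate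
8 | 5,7-dihydroxy-6-[5,7-dihydroxy-2-(4-methoxyphenyl)-4-oxo-4H-chromen-8-yl]-2-(4-methoxyphenyl)-4H-chromen-4-one (racemic) | COc1ccc(-c2cc(=O)c3c(O)c(-c4c(O)cc(O)c5c(=O)cc(-c6ccc(OC)cc6)oc45)c(O)cc3o2)cc1 | target

## Step count and risks

Total: 5 steps. Longest linear sequence: 5 steps (1 → 2 → 4 → 5 → 7 → 8; 3 is a commercial reagent).

**Step 1 (key step).**
- Most likely to go wrong: union through the wrong pair of positions (ortho–ortho or para–para), because all three reactive carbons of 1 are activated by three oxygens. Also over-oxidation of the dimer to trimers, and oxygenation at the free para position to quinones.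
- Fallback: from 1 to 2 by cross-coupling, with the pairing fixed by where the halogens sit. Monobromination of 1 (NBS, CH2Cl2, −78 °C) is expected to give both the para bromide 4-bromo-3,5-bis(benzyloxy)phenol F1 and the ortho bromide 2-bromo-3,5-bis(benzyloxy)phenol F2. Both are needed, so the mixture is separated, not avoided. Miyaura borylation of F1 (B2pin2, PdCl2(dppf), KOAc, dioxane, 90 °C) would give 3,5-bis(benzyloxy)-4-(4,4,5,5-tetramethyl-1,3,2-dioxaborolan-2-yl)phenol F3. Suzuki–Miyaura coupling of F3 with F2 (Pd(OAc)2, SPhos, K3PO4, toluene–H2O, 100 °C) would give 2, where the route is rejoined.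

**Step 4.**
- Most likely to go wrong: acid-induced loss or migration of benzyl groups on the phloroglucinol-type rings; C-trifluoroacetylation of the most electron-rich free ring carbon (the later C6''); intermolecular acylation; or too low an electrophilicity of the strongly stabilized acylium.
- Fallback: closure at oxygen under non-acidic conditions, from 2 to 7. The single free OH on each ring still fixes the direction. Magnesium-mediated ortho-formylation of 2 (MgCl2, Et3N, paraformaldehyde, MeCN, reflux) would give 2',4,6,6'-tetrakis(benzyloxy)-2,4'-dihydroxy-[1,1'-biphenyl]-3,3'-dicarbaldehyde F4. Addition of lithium (4-methoxyphenyl)acetylide (from 1-ethynyl-4-methoxybenzene and n-BuLi, excess, THF, −78 °C) would give the bis(propargylic alcohol) 1,1'-[2',4,6,6'-tetrakis(benzyloxy)-2,4'-dihydroxy-[1,1'-biphenyl]-3,3'-diyl]bis[3-(4-methoxyphenyl)prop-2-yn-1-ol] F5. MnO2 (CH2Cl2, rt) would give the bis-ynone 1,1'-[2',4,6,6'-tetrakis(benzyloxy)-2,4'-dihydroxy-[1,1'-biphenyl]-3,3'-diyl]bis[3-(4-methoxyphenyl)prop-2-yn-1-one] F6. Amine-mediated 6-endo cyclization of each ortho-hydroxyaryl ynone (Et2NH, EtOH, reflux) would give 7, where the route is rejoined.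

**Step 2.**
- Most likely to go wrong: slow addition of the phenol beside the biaryl bond to a β-aryl alkynoate of modest electrophilicity, and competing attack through ring carbon of the ambident phenoxides (leading towards 4-arylcoumarins).
- Fallback: from 2 to 5 with an aldehyde acceptor and an oxidation in place of ester hydrolysis. 3-(4-Methoxyphenyl)prop-2-ynal F7 (from 1-ethynyl-4-methoxybenzene, n-BuLi, then DMF) is a far stronger Michael acceptor and should add both phenols of 2 at room temperature under amine catalysis (DABCO, CH2Cl2). This would give the bis-enal (2Z,2'Z)-3,3'-{[2',4,6,6'-tetrakis(benzyloxy)-[1,1'-biphenyl]-2,4'-diyl]bis(oxy)}bis[3-(4-methoxyphenyl)prop-2-enal] F8. Pinnick oxidation of F8 (NaClO2, NaH2PO4, 2-methylbut-2-ene, t-BuOH–H2O) would give 5, where the route is rejoined.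

**Step 5.**
- Most likely to go wrong: over-reduction of the C2=C3 bonds once the benzyl ethers are gone, or incomplete cleavage of the ethers beside the axis as partly deprotected material precipitates.
- Fallback: from 7 to 8 by non-reductive Lewis-acid dealkylation with a cation scavenger (BCl3, pentamethylbenzene, CH2Cl2, −78 °C to 0 °C). This cleaves benzyl aryl ethers and spares unchelated aryl methyl ethers; it makes no new compound (F0).

## Further compounds

F1 | step 1 | 4-bromo-3,5-bis(benzyloxy)phenol | Oc1cc(OCc2ccccc2)c(Br)c(OCc2ccccc2)c1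
F2 | step 1 | 2-bromo-3,5-bis(benzyloxy)phenol | Oc1cc(OCc2ccccc2)cc(OCc2ccccc2)c1Br
F3 | step 1 | 3,5-bis(benzyloxy)-4-(4,4,5,5-tetramethyl-1,3,2-dioxaborolan-2-yl)phenol | Oc1cc(OCc2ccccc2)c(B2OC(C)(C)C(C)(C)O2)c(OCc2ccccc2)c1
F4 | step 4 | 2',4,6,6'-tetrakis(benzyloxy)-2,4'-dihydroxy-[1,1'-biphenyl]-3,3'-dicarbaldehyde | O=Cc1c(O)c(-c2c(OCc3ccccc3)cc(O)c(C=O)c2OCc2ccccc2)c(OCc2ccccc2)cc1OCc1ccccc1
F5 | step 4 | 1,1'-[2',4,6,6'-tetrakis(benzyloxy)-2,4'-dihydroxy-[1,1'-biphenyl]-3,3'-diyl]bis[3-(4-methoxyphenyl)prop-2-yn-1-ol] (mixture of diastereomers; both carbinol centres are removed in the next operation) | OC(C#Cc1ccc(OC)cc1)c1c(O)c(-c2c(OCc3ccccc3)cc(O)c(C(O)C#Cc3ccc(OC)cc3)c2OCc2ccccc2)c(OCc2ccccc2)cc1OCc1ccccc1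
F6 | step 4 | 1,1'-[2',4,6,6'-tetrakis(benzyloxy)-2,4'-dihydroxy-[1,1'-biphenyl]-3,3'-diyl]bis[3-(4-methoxyphenyl)prop-2-yn-1-one] | O=C(C#Cc1ccc(OC)cc1)c1c(O)c(-c2c(OCc3ccccc3)cc(O)c(C(=O)C#Cc3ccc(OC)cc3)c2OCc2ccccc2)c(OCc2ccccc2)cc1OCc1ccccc1
F7 | step 2 | 3-(4-methoxyphenyl)prop-2-ynal | O=CC#Cc1ccc(OC)cc1
F8 | step 2 | (2Z,2'Z)-3,3'-{[2',4,6,6'-tetrakis(benzyloxy)-[1,1'-biphenyl]-2,4'-diyl]bis(oxy)}bis[3-(4-methoxyphenyl)prop-2-enal] | O=C/C=C(\Oc1cc(OCc2ccccc2)cc(OCc2ccccc2)c1-c1c(OCc2ccccc2)cc(O/C(=C\C=O)c2ccc(OC)cc2)cc1OCc1ccccc1)c1ccc(OC)cc1
F0 | step 5 | none | none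
A1 | alternative 1 | acacetin, 5,7-dihydroxy-2-(4-methoxyphenyl)-4H-chromen-4-one | COc1ccc(-c2cc(=O)c3c(O)cc(O)cc3o2)cc1
A2 | alternative 1 | 5,7-bis(benzyloxy)-6-iodo-2-(4-methoxyphenyl)-4H-chromen-4-one | COc1ccc(-c2cc(=O)c3c(OCc4ccccc4)c(I)c(OCc4ccccc4)cc3o2)cc1
A3 | alternative 1 | 5,7-bis(benzyloxy)-2-(4-methoxyphenyl)-8-(4,4,5,5-tetramethyl-1,3,2-dioxaborolan-2-yl)-4H-chromen-4-one | COc1ccc(-c2cc(=O)c3c(OCc4ccccc4)cc(OCc4ccccc4)c(B5OC(C)(C)C(C)(C)O5)c3o2)cc1
A4 | alternative 2 | 1,1'-(2,2',4,4',6,6'-hexahydroxy-[1,1'-biphenyl]-3,3'-diyl)di(ethan-1-one) | CC(=O)c1c(O)cc(O)c(-c2c(O)cc(O)c(C(C)=O)c2O)c1O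
A5 | alternative 2 | (2E,2'E)-1,1'-(2,2',4,4',6,6'-hexahydroxy-[1,1'-biphenyl]-3,3'-diyl)bis[3-(4-methoxyphenyl)prop-2-en-1-one] | COc1ccc(/C=C/C(=O)c2c(O)cc(O)c(-c3c(O)cc(O)c(C(=O)/C=C/c4ccc(OC)cc4)c3O)c2O)cc1
A6 | alternative 2 | 6,6''-biacacetin, 5,7-dihydroxy-6-[5,7-dihydroxy-2-(4-methoxyphenyl)-4-oxo-4H-chromen-6-yl]-2-(4-methoxyphenyl)-4H-chromen-4-one | COc1ccc(-c2cc(=O)c3c(O)c(-c4c(O)cc5oc(-c6ccc(OC)cc6)cc(=O)c5c4O)c(O)cc3o2)cc1
A7 | alternative 2 | 8,8''-biacacetin, 5,7-dihydroxy-8-[5,7-dihydroxy-2-(4-methoxyphenyl)-4-oxo-4H-chromen-8-yl]-2-(4-methoxyphenyl)-4H-chromen-4-one | COc1ccc(-c2cc(=O)c3c(O)cc(O)c(-c4c(O)cc(O)c5c(=O)cc(-c6ccc(OC)cc6)oc45)c3o2)cc1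
A8 | alternative 3 | 7-O–8'' diaryl ether of two acacetin units, 7-{[5,7-dihydroxy-2-(4-methoxyphenyl)-4-oxo-4H-chromen-8-yl]oxy}-5-hydroxy-2-(4-methoxyphenyl)-4H-chromen-4-one | COc1ccc(-c2cc(=O)c3c(O)cc(Oc4c(O)cc(O)c5c(=O)cc(-c6ccc(OC)cc6)oc45)cc3o2)cc1
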